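At 3.0 h the flask is read for how much has reacted, and at 20 min for which product leads.

| setting | Monday's | Saturday's | Friday's | flask |
|---|---|---|---|---|
| left-handed substrate | 0.10 M | 0.10 M | 0.10 M | 0.10 M |
| right-handed substrate | 0.10 M | 0.10 M | 0.10 M | 0.10 M |
| partner | 0.060 M | 0.24 M | 0.12 M | 0.120 M |
| free catalyst | 0.10 mM | 0.10 mM | 0.20 mM | 0.10 mM |
| remark | run made earlier | run made earlier | run made earlier |  |
| time |  |  |  | 3.0 h |

| run | time / h | left-handed product / % | right-handed product / % | left-handed substrate / % |
|---|---|---|---|---|
| Monday's | 0.333 | 5.0 | 2.9 | 41.2 |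
| Monday's | 0.667 | 7.0 | 7.0 | 35.7 |
| Monday's | 1.00 | 7.1 | 7.2 | 36.0 |
| Monday's | 1.33 | 9.0 | 10.2 | 32.4 |
| Monday's | 1.50 | 8.0 | 10.1 | 33.5 |
| Monday's | 2.00 | 10.9 | 11.8 | 31.3 |
| Monday's | 2.50 | 11.3 | 9.9 | 29.7 |
| Saturday's | 0.200 | 17.3 | 7.8 | 28.1 |
| Saturday's | 0.333 | 17.3 | 13.5 | 18.9 |
| Saturday's | 0.417 | 17.9 | 15.3 | 17.6 |
| Saturday's | 0.667 | 21.0 | 18.8 | 12.5 |
| Saturday's | 1.00 | 23.5 | 23.2 | 6.7 |
| Saturday's | 1.50 | 26.2 | 25.7 | 3.9 |
| Saturday's | 2.50 | 24.5 | 26.7 | 0 |
| Friday's | 0.200 | 13.0 | 7.8 | 29.7 |
| Friday's | 0.667 | 19.9 | 16.7 | 15.3 |
| Friday's | 1.00 | 20.2 | 18.4 | 11.5 |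
| Friday's | 1.50 | 21.3 | 20.6 | 9.2 |
| Friday's | 2.50 | 21.9 | 21.6 | 8.9 |

(standard deviation of a reading: 1 percentage point)

- free catalyst is single-handed; left-handed substrate and right-handed substrate are mirror images of each other, charged as a racemate, each of them at the stated concentration
- an excess is the difference of the two amounts in percent of their sum
- an excess is below zero if the other one leads

- excess of left-handed product over right-handed product in the product at 20 min
- excess of left-handed product over right-handed product in the product at 3.0 h
- part of the left-handed substrate and right-handed substrate charged together that has reacted at 3.0 h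

Two chemists dispute the reading at 3.0 h. Rosa counts charges: the flask holds 1.20 equivalents of partner on the left-handed substrate, so that substrate is the limiting reagent, and the reaction should end near its charge, 50.0% of both substrates together. Saturday's run is her witness: at 2.50 h left-handed substrate read 0% and product 51.2%.

Tomas points to Friday's run, where left-handed substrate still read 8.9% at 2.50 h while the readings of product had nearly levelled. There product, set against partner charged on the same percent scale, gives a share 0.725, and Monday's last reading gives 0.707, with 0.060 M of partner and 0.10 mM of catalyst. He defines the usable partner U as Friday's share times the partner charged, in percent of both substrates together. For the flask U is 43.5%, below Rosa's figure, so he expects product to stop there.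

My own reckoning takes U as the far end and Friday's run for the way there, since it has the flask's charges with twice the catalyst. If progress goes with catalyst times time, the flask at 3.0 h stands where Friday stood at 1.50 h, half that time: 41.9% reacted, just under U.

The forecast, also on the partner side, says an excess of left-handed product of 25% at 20 min and 0.5% at 3.0 h with “the products are essentially equalised”, and 40% reacted, below my figure.

The flask gives an excess of left-handed product of 17.7% at 20 min and 0.431% at 3.0 h, and 38.5% reacted.

    free catalyst + left-handed substrate ⇌ catalyst intermediate A (K = 47.0 /M, k = 180 /M/s)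
    free catalyst + right-handed substrate ⇌ catalyst intermediate B (K = 14.0 /M, k = 530 /M/s)
    partner + catalyst intermediate A → free catalyst + left-handed product (k = 6.60 /M/s)
    partner + catalyst intermediate B → free catalyst + right-handed product (k = 0.450 /M/s)
    left-handed product ⇌ right-handed product (k = 0.00160 /s)
    partner ⇌ dormant form (K = 1.20, k = 4.70 × 10⁻⁴ /s)
    free catalyst → spent catalyst (k = 5.10 × 10⁻⁴ /s)

That is 88.5% of U, and unbound left-handed substrate still stands at 12.9% of both substrates charged together, so at 3.0 h Tomas's side holds for this flask. At 3.0 h spent catalyst stands at 73.5% of the catalyst charged, and partner at 15.5% of its own charge beside 0.0244 M of dormant form. Rosa's region shows in a neighbouring flask with 0.48 M of partner: U is 174%, far above the left-handed charge. There left-handed substrate falls to 0.027% of its charge at 3.0 h, as Rosa reckoned, but 60.2% has reacted, more than her figure, and right-handed substrate stands at 39.8% of both substrates charged together.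

(The earlier runs and the new flask were generated by integration for substances that don't exist.)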